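In molar units, what stands in this flask? A racemate of left-handed substrate and right-handed substrate, with reagent, a single-handed free catalyst and an impurity. The winter run is this same flask, followed so far.

common to all: left-handed substrate 0.40 M; right-handed substrate 0.40 M; free catalyst 0.5 mol%; impurity 0.91 mM
- winter: reagent 1.2 equiv; the very flask that is asked about, followed so far
- flask: reagent 1.20 equiv

- winter (time / h: left-handed product / %): 0.133: 6.0; 0.333: 13.4; 0.667: 20.5; 1.00: 24.4; 1.33: 28.1; 2.00: 32.5; 2.50: 33.8

(standard deviation of a reading: 0.3 percentage points)

- free catalyst is single-handed; left-handed substrate and right-handed substrate are mirror images of each other, charged as a racemate, each of them at the stated concentration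
- no earlier run changes the charge of free catalyst; that part of a forecast is a guess

* apparent order in free catalyst when 50% of the left-handed substrate and right-handed substrate together are converted (percent change of the rate of making left-handed product for one percent more free catalyst charged)
* factor on the rate of making left-handed product when 50% of the left-handed substrate and right-handed substrate together are converted if free catalyst is charged twice over

Which charge falls short of its demand? Reagent, if each substrate molecule converted takes one reagent, which I assume: 0.480 M stands against 0.800 M of substrates together. It is the limiting reagent, and total conversion has a ceiling of 60.0%.

And at the conversion asked about? At 50% the balance leaves 0.0800 M. This [reagent] at a fixed total conversion, charge less use, is what I carry: the reagent margin.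

Do the readings test the assumption? No. The last reading of the winter run, 33.8% at 2.50 h, counts left-handed product alone and lies below the ceiling.

What has the margin to do with the catalyst? It contains no catalyst term. So if the split between the substrates holds, the factor on the rate at fixed conversion is the factor on working catalyst.

How much catalyst works? No run varied it, so this is my guess. The loading on left-handed substrate gives 2.00 mM. If each impurity removes one catalyst, 1.09 mM remains, which gives an order of 1.83 and a doubling factor of 2.83.

The forecast, which differs from my figures, gives an order of 1.3 (0.9 to 1.9) and a factor of 2.3 (1.7 to 3.4), and says: “this is a guess and the ranges are wide”.

The flask reaches 50% at 2.65 h and gives an order of 1.4 and a factor of 2.16, lower than my figures. There 45.5% of the catalyst is spent catalyst and 39.9% is free catalyst; resting dimer, which holds 14.6% of the catalyst at 4.00 h, is also outside the working round.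

    reagent + free catalyst + left-handed substrate → free catalyst + left-handed product (k = 47.0 M⁻² min⁻¹)
    reagent + free catalyst + right-handed substrate → free catalyst + right-handed product (k = 15.0 M⁻² min⁻¹)
    2 free catalyst ⇌ resting dimer, settled at all times (K = 230 M⁻¹)
    free catalyst + impurity → spent catalyst (k = 4600 M⁻¹ min⁻¹)

Per free catalyst at the charged concentrations, the step to left-handed product runs at 540 h⁻¹ against 170 h⁻¹ for the step to right-handed product, a selectivity factor of 3.13. After 80.0 h the flask holds 40.0% left-handed product and 20.0% right-handed product with reagent at 0%, together 60.0% against the ceiling of 60.0%. In a second flask with twice the reagent the margin at 50% becomes 0.560 M, which is 7.00 times 0.0800 M, and the rate there rises by a factor of 7.00.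

(The readings come from a simulation with constants of no real substance, noise included.)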